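**Plan**

- Retrosynthesis: the C2–C3 bond of ring C is cut by a retro-α-ketol shift (C2 returns from C3 to the C4 carbon), contracting ring C to a 3-formyl-2,3-dihydrobenzofuran-3-ol. That ring is cut at C2–C(carbinol) (retro Norrish–Yang), then at C4a–C4 (aryl–acyl), C6–C1'' (geranyl) and O1–C2 (benzylic ether).
- Feature used: ring C is an α-hydroxy ketone, C3 carrying OH and H next to the C4 carbonyl on C4a of ring A. It is therefore the stable ketol isomer of a five-membered ring in which C2 and the formyl carbon (future C3) both sit on the carbinol carbon (future C4).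
- Forward: ring B (isovanillin) is joined to ring A (phloroglucinol) through O1–C2; the geranyl chain and then a two-carbon keto ester are put on ring A by two ortho-lithiations; light closes the five-membered ring; a 1,2-shift of C2 expands it to ring C; MOM removal ends the route.
- Stereochemistry: C2 comes from the photocyclisation of an 8-phenylmenthyl keto ester plus separation of diastereomers, and is carried through the shift with retention. C3 is set in the shift itself (open anti transition state, trans and thermodynamically favoured). The E olefin comes from geranyl bromide.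

Key step: step 11

Assumption: the (1R,2S,5R)-8-phenylmenthyl ester is taken to favour the 2R photoproduct with the aryl group cis to the hydroxyl; if the 2S series prevails, the enantiomeric auxiliary is used and nothing else changes. (Geranyl = (2E)-3,7-dimethylocta-2,6-dien-1-yl throughout.)

**Route**

Step 1
Reactants: 1 phloroglucinol
Product: 2 3,5-bis(methoxymethoxy)phenol
Conditions: MOMCl (2.0 equiv), i-Pr2NEt, DMF, 0 °C → rt; chromatography
Reagents that add atoms: chloromethyl methyl ether (MOMCl), COCCl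
Why: Base-mediated O-alkylation (MOM ether formation) of a triol whose hydroxyls are equivalent, so two equivalents should give a statistical mixture from which the symmetric bis-ether is separated and the mono-ether recycled.

Step 2
Reactants: 3 isovanillin
Product: 4 4-methoxy-3-(methoxymethoxy)benzaldehyde
Conditions: MOMCl, i-Pr2NEt, CH2Cl2, 0 °C → rt
Reagents that add atoms: chloromethyl methyl ether (MOMCl), COCCl
Why: The same MOM ether formation on the single phenol of isovanillin, the aldehyde being inert to MOMCl and amine base.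

Step 3
Reactants: 4 4-methoxy-3-(methoxymethoxy)benzaldehyde
Product: 5 [4-methoxy-3-(methoxymethoxy)phenyl]methanol
Conditions: NaBH4, MeOH, 0 °C
Reagents that add atoms: none
Why: Borohydride reduction of an aryl aldehyde to the benzylic alcohol, which leaves the acetal untouched.

Step 4
Reactants: 2 3,5-bis(methoxymethoxy)phenol; 5 [4-methoxy-3-(methoxymethoxy)phenyl]methanol
Product: 6 1-{[4-methoxy-3-(methoxymethoxy)benzyl]oxy}-3,5-bis(methoxymethoxy)benzene
Conditions: PPh3, DIAD, THF, 0 °C → rt
Reagents that add atoms: none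
Why: Mitsunobu etherification, in which the acidic phenol displaces the oxyphosphonium of the primary benzylic alcohol by SN2 under neutral conditions that the MOM ethers tolerate.

Step 5
Reactants: 6 1-{[4-methoxy-3-(methoxymethoxy)benzyl]oxy}-3,5-bis(methoxymethoxy)benzene; 7 geranyl bromide
Product: 9 2-geranyl-5-{[4-methoxy-3-(methoxymethoxy)benzyl]oxy}-1,3-bis(methoxymethoxy)benzene, via aryllithium 8 (not isolated)
Conditions: n-BuLi, THF, 0 °C; CuI (10 mol %), then 7, −78 °C → rt
Reagents that add atoms: none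
Why: Directed ortho-metalation at the carbon flanked by the two MOM ethers (the strongest, cooperative directing pair), followed by copper-catalysed SN2 coupling of the aryllithium with the allylic bromide, which keeps the E double bond.

Step 6
Reactants: 10 (−)-8-phenylmenthol, (1R,2S,5R)-5-methyl-2-(2-phenylpropan-2-yl)cyclohexan-1-ol; 11 oxalyl chloride
Product: 12 (1R,2S,5R)-5-methyl-2-(2-phenylpropan-2-yl)cyclohexyl chloro(oxo)acetate
Conditions: 11 (3 equiv), CH2Cl2, 0 °C → rt; excess 11 removed in vacuo
Reagents that add atoms: none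
Why: Acylation of the secondary alcohol by one chloride of excess oxalyl chloride gives the half-ester chloride without touching the three stereocenters of the auxiliary.

Step 7
Reactants: 9 2-geranyl-5-{[4-methoxy-3-(methoxymethoxy)benzyl]oxy}-1,3-bis(methoxymethoxy)benzene; 12 (1R,2S,5R)-5-methyl-2-(2-phenylpropan-2-yl)cyclohexyl chloro(oxo)acetate
Product: 15 (1R,2S,5R)-5-methyl-2-(2-phenylpropan-2-yl)cyclohexyl 2-[3-geranyl-6-{[4-methoxy-3-(methoxymethoxy)benzyl]oxy}-2,4-bis(methoxymethoxy)phenyl]-2-oxoacetate, via aryllithium 13 (not isolated), via arylcopper 14 (not isolated)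
Conditions: n-BuLi, TMEDA, THF, 0 °C; CuBr·SMe2, −78 °C; then 12, −78 → −20 °C
Reagents that add atoms: none
Why: Second directed ortho-metalation at the only ring A hydrogen left (between a MOM ether and the benzyloxy oxygen), lithium-to-copper exchange and acylation of the arylcopper by the acid chloride, an organocopper ketone synthesis that stops at the keto ester.

Step 8
Reactants: 15 (1R,2S,5R)-5-methyl-2-(2-phenylpropan-2-yl)cyclohexyl 2-[3-geranyl-6-{[4-methoxy-3-(methoxymethoxy)benzyl]oxy}-2,4-bis(methoxymethoxy)phenyl]-2-oxoacetate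
Product: 16 (1R,2S,5R)-5-methyl-2-(2-phenylpropan-2-yl)cyclohexyl (2R,3R)-5-geranyl-3-hydroxy-2-[4-methoxy-3-(methoxymethoxy)phenyl]-4,6-bis(methoxymethoxy)-2,3-dihydro-1-benzofuran-3-carboxylate (aryl cis to hydroxyl)
Conditions: hν (365 nm), degassed benzene, 0.005 M, 20 °C; separation of diastereomers on Et3N-deactivated SiO2
Reagents that add atoms: none
Why: Norrish–Yang photocyclisation: the n,π* excited keto ester abstracts a benzylic ether hydrogen by 1,6-transfer (this C–H is weaker than the MOM methylene C–H beside the ketone) and the 1,5-biradical closes to the dihydrobenzofuranol, creating C2 and C3 with the aryl group trans to the ester, the face being biased by the phenyl group of the auxiliary stacked over the keto ester and the 2R series being secured by chromatographic separation of the diastereomers.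

Step 9
Reactants: 16 (1R,2S,5R)-5-methyl-2-(2-phenylpropan-2-yl)cyclohexyl (2R,3R)-5-geranyl-3-hydroxy-2-[4-methoxy-3-(methoxymethoxy)phenyl]-4,6-bis(methoxymethoxy)-2,3-dihydro-1-benzofuran-3-carboxylate
Product: 17 (2R,3S)-5-geranyl-3-(hydroxymethyl)-2-[4-methoxy-3-(methoxymethoxy)phenyl]-4,6-bis(methoxymethoxy)-2,3-dihydro-1-benzofuran-3-ol
Conditions: LiAlH4, THF, 0 °C → rt; aqueous work-up
Reagents that add atoms: none
Why: LiAlH4 reduction of the ester to the primary alcohol releases the auxiliary alcohol 10 for reuse and touches no stereocenter (C3 changes from R to S only because the CIP ranking of its substituents changes).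

Step 10
Reactants: 17 (2R,3S)-5-geranyl-3-(hydroxymethyl)-2-[4-methoxy-3-(methoxymethoxy)phenyl]-4,6-bis(methoxymethoxy)-2,3-dihydro-1-benzofuran-3-ol
Product: 18 (2R,3R)-5-geranyl-3-hydroxy-2-[4-methoxy-3-(methoxymethoxy)phenyl]-4,6-bis(methoxymethoxy)-2,3-dihydro-1-benzofuran-3-carbaldehyde
Conditions: SO3·pyridine, DMSO, i-Pr2NEt, CH2Cl2, 0 °C
Reagents that add atoms: none
Why: Parikh–Doering oxidation converts only the primary alcohol into the aldehyde, the tertiary alcohol being unable to react, and its basic medium avoids acid-induced dehydration of the tertiary benzylic alcohol to the benzofuran.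

Step 11
Reactants: 18 (2R,3R)-5-geranyl-3-hydroxy-2-[4-methoxy-3-(methoxymethoxy)phenyl]-4,6-bis(methoxymethoxy)-2,3-dihydro-1-benzofuran-3-carbaldehyde
Product: 21 (2R,3R)-6-geranyl-3-hydroxy-2-[4-methoxy-3-(methoxymethoxy)phenyl]-5,7-bis(methoxymethoxy)-2,3-dihydro-4H-chromen-4-one, via aldehyde alkoxide 19 (not isolated), via ketol alkoxide 20 (not isolated)
Conditions: KOt-Bu (1.0 equiv), 18-crown-6, THF, −40 → 0 °C; then AcOH, −40 °C
Reagents that add atoms: none
Why: Proposed new method: KOt-Bu deprotonates the tertiary hydroxyl, and in alkoxide 19 the C3–C2 σ bond shifts to the formyl carbon while the carbinol carbon becomes the C4 carbonyl, an anionic α-ketol (acyloin) rearrangement that has not been shown on a 3-formyl-2,3-dihydrobenzofuran-3-ol; the closest known reactions are the base-induced ring expansions of 1-hydroxycycloalkanecarbaldehydes to 2-hydroxycycloalkanones and the D-homoannulation of 17-hydroxy-20-oxo steroids. Ring C is closed by ring expansion: the 1,2-shift of the ring atom C2 inserts the formyl carbon into the five-membered ring and so turns it into the six-membered pyranone, without any exo or endo cyclisation. C2 migrates with retention, so its R configuration from step 8 is carried over. The new C3 centre is controlled by the open transition state of the crown-ether-separated potassium alkoxide, in which the alkoxide and formyl oxygens lie anti and C2 therefore reaches the formyl face that gives 3R, the 2,3-trans isomer that is also the more stable one. The step needs C2 to migrate in place of the ring A carbon C3a: in an anionic shift the migrating carbon takes up negative charge, which the benzylic C2 accommodates and the carbon of the trioxygenated, electron-rich ring A does not, and only C2 migration leads to the conjugated aryl ketone, the thermodynamic sink of this reversible rearrangement. Base in place of a Lewis acid also spares the MOM ethers and prevents ionisation of the tertiary benzylic alcohol towards the benzofuran.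

Step 12
Reactants: 21 (2R,3R)-6-geranyl-3-hydroxy-2-[4-methoxy-3-(methoxymethoxy)phenyl]-5,7-bis(methoxymethoxy)-2,3-dihydro-4H-chromen-4-one
Product: 22 4'-O-methyldiplacol, (2R,3R)-6-geranyl-3,5,7-trihydroxy-2-(3-hydroxy-4-methoxyphenyl)-2,3-dihydro-4H-chromen-4-one
Conditions: 3 M aq HCl, MeOH, 45 °C
Reagents that add atoms: none
Why: Acid-catalysed acetal exchange with methanol (MOM ether cleavage) frees the three phenols as dimethoxymethane, under conditions mild enough to leave the geranyl olefins and the C2 and C3 centres unchanged.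

**Compound list**

1 | phloroglucinol | Oc1cc(O)cc(O)c1 | starting material
2 | 3,5-bis(methoxymethoxy)phenol | COCOc1cc(O)cc(OCOC)c1 | intermediate
3 | isovanillin | COc1ccc(C=O)cc1O | starting material
4 | 4-methoxy-3-(methoxymethoxy)benzaldehyde | COCOc1cc(C=O)ccc1OC | intermediate
5 | [4-methoxy-3-(methoxymethoxy)phenyl]methanol | COCOc1cc(CO)ccc1OC | intermediate
6 | 1-{[4-methoxy-3-(methoxymethoxy)benzyl]oxy}-3,5-bis(methoxymethoxy)benzene | COCOc1cc(OCOC)cc(OCc2ccc(OC)c(OCOC)c2)c1 | intermediate
7 | geranyl bromide, (2E)-1-bromo-3,7-dimethylocta-2,6-diene | CC(C)=CCC/C(C)=C/CBr | starting material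
8 | {4-{[4-methoxy-3-(methoxymethoxy)benzyl]oxy}-2,6-bis(methoxymethoxy)phenyl}lithium | [Li]c1c(OCOC)cc(OCc2ccc(OC)c(OCOC)c2)cc1OCOC | intermediate
9 | 2-geranyl-5-{[4-methoxy-3-(methoxymethoxy)benzyl]oxy}-1,3-bis(methoxymethoxy)benzene | COCOc1cc(OCc2ccc(OC)c(OCOC)c2)cc(OCOC)c1C/C=C(\C)CCC=C(C)C | intermediate
10 | (−)-8-phenylmenthol, (1R,2S,5R)-5-methyl-2-(2-phenylpropan-2-yl)cyclohexan-1-ol | O[C@@H]1C[C@H](C)CC[C@H]1C(C)(C)c1ccccc1 | starting material
11 | oxalyl chloride | O=C(Cl)C(=O)Cl | starting material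
12 | (1R,2S,5R)-5-methyl-2-(2-phenylpropan-2-yl)cyclohexyl chloro(oxo)acetate | O=C(Cl)C(=O)O[C@@H]1C[C@H](C)CC[C@H]1C(C)(C)c1ccccc1 | intermediate
13 | {3-geranyl-6-{[4-methoxy-3-(methoxymethoxy)benzyl]oxy}-2,4-bis(methoxymethoxy)phenyl}lithium | [Li]c1c(OCc2ccc(OC)c(OCOC)c2)cc(OCOC)c(C/C=C(\C)CCC=C(C)C)c1OCOC | intermediate
14 | {3-geranyl-6-{[4-methoxy-3-(methoxymethoxy)benzyl]oxy}-2,4-bis(methoxymethoxy)phenyl}copper | [Cu]c1c(OCc2ccc(OC)c(OCOC)c2)cc(OCOC)c(C/C=C(\C)CCC=C(C)C)c1OCOC | intermediate
15 | (1R,2S,5R)-8-phenylmenthyl 2-[3-geranyl-6-{[4-methoxy-3-(methoxymethoxy)benzyl]oxy}-2,4-bis(methoxymethoxy)phenyl]-2-oxoacetate | COc1ccc(COc2cc(OCOC)c(C/C=C(\C)CCC=C(C)C)c(OCOC)c2C(=O)C(=O)O[C@@H]2C[C@H](C)CC[C@H]2C(C)(C)c2ccccc2)cc1OCOC | intermediate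
16 | (1R,2S,5R)-8-phenylmenthyl (2R,3R)-5-geranyl-3-hydroxy-2-[4-methoxy-3-(methoxymethoxy)phenyl]-4,6-bis(methoxymethoxy)-2,3-dihydro-1-benzofuran-3-carboxylate | COc1ccc([C@H]2Oc3cc(OCOC)c(C/C=C(\C)CCC=C(C)C)c(OCOC)c3[C@]2(O)C(=O)O[C@@H]2C[C@H](C)CC[C@H]2C(C)(C)c2ccccc2)cc1OCOC | intermediate
17 | (2R,3S)-5-geranyl-3-(hydroxymethyl)-2-[4-methoxy-3-(methoxymethoxy)phenyl]-4,6-bis(methoxymethoxy)-2,3-dihydro-1-benzofuran-3-ol | COc1ccc([C@H]2Oc3cc(OCOC)c(C/C=C(\C)CCC=C(C)C)c(OCOC)c3[C@]2(O)CO)cc1OCOC | intermediate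
18 | (2R,3R)-5-geranyl-3-hydroxy-2-[4-methoxy-3-(methoxymethoxy)phenyl]-4,6-bis(methoxymethoxy)-2,3-dihydro-1-benzofuran-3-carbaldehyde | COc1ccc([C@H]2Oc3cc(OCOC)c(C/C=C(\C)CCC=C(C)C)c(OCOC)c3[C@]2(O)C=O)cc1OCOC | intermediate
19 | potassium 3-alkoxide of 18 | COc1ccc([C@H]2Oc3cc(OCOC)c(C/C=C(\C)CCC=C(C)C)c(OCOC)c3[C@]2([O-])C=O)cc1OCOC.[K+] | intermediate
20 | potassium 3-alkoxide of 21 | COc1ccc([C@H]2Oc3cc(OCOC)c(C/C=C(\C)CCC=C(C)C)c(OCOC)c3C(=O)[C@@H]2[O-])cc1OCOC.[K+] | intermediate
21 | (2R,3R)-6-geranyl-3-hydroxy-2-[4-methoxy-3-(methoxymethoxy)phenyl]-5,7-bis(methoxymethoxy)-2,3-dihydro-4H-chromen-4-one (5,7,3'-tri-O-MOM-4'-O-methyldiplacol) | COc1ccc([C@H]2Oc3cc(OCOC)c(C/C=C(\C)CCC=C(C)C)c(OCOC)c3C(=O)[C@@H]2O)cc1OCOC | intermediate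
22 | 4'-O-methyldiplacol, (2R,3R)-6-geranyl-3,5,7-trihydroxy-2-(3-hydroxy-4-methoxyphenyl)-2,3-dihydro-4H-chromen-4-one | COc1ccc([C@H]2Oc3cc(O)c(C/C=C(\C)CCC=C(C)C)c(O)c3C(=O)[C@@H]2O)cc1O | target

**Step count and risks**

Total: 12 steps. Longest linear sequence: 10 steps (3 → 4 → 5 → 6 → 9 → 15 → 16 → 17 → 18 → 21 → 22).

Steps most likely to fail:

1. Step 11 (Proposed new method). What may go wrong: the ring A carbon C3a migrates in place of C2, and the resulting 3-oxo isomer enolises at C2 so that the C2 configuration erodes; or the shift stalls and the aldehyde is consumed by other base-induced pathways. Fallback, using known flavonoid chemistry in which ring C is closed by epoxide opening instead of ring expansion: it sets out from 9 and comes back to the route at 21. Aryllithium 13, made from 9 as in step 7, is quenched with N-methoxy-N-methylacetamide to give the acetophenone F1. Claisen–Schmidt condensation of F1 with aldehyde 4 (KOH, EtOH) gives the chalcone F2. Juliá–Colonna epoxidation (poly-L-leucine, urea–H2O2, DBU, THF) gives the (2R,3S)-epoxy ketone F3. DDQ in wet CH2Cl2 removes the electron-rich benzyl group from the oxygen ortho to the ketone, giving the hydroxy epoxy ketone F4 and returning aldehyde 4. With a trace of acid the freed phenol opens the epoxide at the benzylic carbon with inversion (6-endo) and should give 21.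

2. Step 8. What may go wrong: low facial selectivity in the closure of the 1,5-biradical, leaving little of the 2R series, made worse if the diastereomers resist separation. Fallback, in which the absolute configuration rests on a resolution and no longer on induction: it sets out from 9 and comes back at 17. Aryllithium 13 is quenched with dimethyl oxalate to give the methyl keto ester F5, which is irradiated as in step 8 to the racemic methyl hydroxy ester F6. LiAlH4 reduction gives the racemic diol, that is 17 together with the (2S,3R)-diol F7, and preparative chromatography on a chiral stationary phase delivers 17.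

3. Step 7. What may go wrong: deprotonation at the benzylic ether CH2 or on ring B in place of ring A, or double addition to the oxalyl unit. Fallback, which fixes the metalation site by a halogen: it sets out from 9 and comes back at aryllithium 13. NBS (CH2Cl2, −78 °C) should brominate the only free position of ring A, the most electron-rich ring, to give the aryl bromide F8. Bromine–lithium exchange (n-BuLi, THF, −78 °C) then gives 13 without any deprotonation, and step 7 continues from the copper transmetalation.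

**Further compounds**

F1 | step 11 | 1-[3-geranyl-6-{[4-methoxy-3-(methoxymethoxy)benzyl]oxy}-2,4-bis(methoxymethoxy)phenyl]ethanone | COc1ccc(COc2cc(OCOC)c(C/C=C(\C)CCC=C(C)C)c(OCOC)c2C(C)=O)cc1OCOC
F2 | step 11 | (E)-1-[3-geranyl-6-{[4-methoxy-3-(methoxymethoxy)benzyl]oxy}-2,4-bis(methoxymethoxy)phenyl]-3-[4-methoxy-3-(methoxymethoxy)phenyl]prop-2-en-1-one | COc1ccc(/C=C/C(=O)c2c(OCc3ccc(OC)c(OCOC)c3)cc(OCOC)c(C/C=C(\C)CCC=C(C)C)c2OCOC)cc1OCOC
F3 | step 11 | [3-geranyl-6-{[4-methoxy-3-(methoxymethoxy)benzyl]oxy}-2,4-bis(methoxymethoxy)phenyl]{(2R,3S)-3-[4-methoxy-3-(methoxymethoxy)phenyl]oxiran-2-yl}methanone | COc1ccc([C@@H]2O[C@H]2C(=O)c2c(OCc3ccc(OC)c(OCOC)c3)cc(OCOC)c(C/C=C(\C)CCC=C(C)C)c2OCOC)cc1OCOC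
F4 | step 11 | [3-geranyl-6-hydroxy-2,4-bis(methoxymethoxy)phenyl]{(2R,3S)-3-[4-methoxy-3-(methoxymethoxy)phenyl]oxiran-2-yl}methanone | COc1ccc([C@@H]2O[C@H]2C(=O)c2c(O)cc(OCOC)c(C/C=C(\C)CCC=C(C)C)c2OCOC)cc1OCOC
F5 | step 8 | methyl 2-[3-geranyl-6-{[4-methoxy-3-(methoxymethoxy)benzyl]oxy}-2,4-bis(methoxymethoxy)phenyl]-2-oxoacetate | COc1ccc(COc2cc(OCOC)c(C/C=C(\C)CCC=C(C)C)c(OCOC)c2C(=O)C(=O)OC)cc1OCOC
F6 | step 8 | racemic methyl (2R*,3R*)-5-geranyl-3-hydroxy-2-[4-methoxy-3-(methoxymethoxy)phenyl]-4,6-bis(methoxymethoxy)-2,3-dihydro-1-benzofuran-3-carboxylate (both enantiomers) | COc1ccc([C@H]2Oc3cc(OCOC)c(C/C=C(\C)CCC=C(C)C)c(OCOC)c3[C@]2(O)C(=O)OC)cc1OCOC.COc1ccc([C@@H]2Oc3cc(OCOC)c(C/C=C(\C)CCC=C(C)C)c(OCOC)c3[C@@]2(O)C(=O)OC)cc1OCOC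
F7 | step 8 | (2S,3R)-5-geranyl-3-(hydroxymethyl)-2-[4-methoxy-3-(methoxymethoxy)phenyl]-4,6-bis(methoxymethoxy)-2,3-dihydro-1-benzofuran-3-ol, the enantiomer of 17 | COc1ccc([C@@H]2Oc3cc(OCOC)c(C/C=C(\C)CCC=C(C)C)c(OCOC)c3[C@@]2(O)CO)cc1OCOC
F8 | step 7 | 2-bromo-4-geranyl-1-{[4-methoxy-3-(methoxymethoxy)benzyl]oxy}-3,5-bis(methoxymethoxy)benzene | COc1ccc(COc2cc(OCOC)c(C/C=C(\C)CCC=C(C)C)c(OCOC)c2Br)cc1OCOC
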